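**Plan**

1. Numbering is that of the eudesmane skeleton (ring A = C1–C5 and C10, ring B = C5–C10, C11 = carbinol carbon on C7). Retrosynthesis: cut the C3–O ester, turn the C3/C4 diol back into a C3=C4 alkene, open ring A at C3=C4 (metathesis), then cut C5–C6 and C7–C8 together, which leaves a cyclobutanone (C8, C5, C10, C9) and the alkyne HC6≡C7–C11; the cyclobutanone is cut at C10–C1 and then into a vinylketene equivalent and propyne.
2. Enabling feature: ring B is a cyclohex-2-enone whose edge C8(=O)–C7=C6–C5 is an alkyne unit lodged between an acyl carbon and an sp3 carbon, the retron of a two-carbon ring expansion of a cyclobutanone. While C4 is still an isopropenyl carbon, C5 is allylic, so its bond to C8 is the one that should open with release of ring strain.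
3. Forward order: four-membered ring ([2+2]), quaternary C10 (conjugate addition), ring B (alkyne insertion, which also brings in C11 with its oxygen), ring A (ring-closing metathesis), then diol and ester.
4. Stereochemistry: C5 from a C2-symmetric pyrrolidine auxiliary in the [2+2]; C10 by addition anti to the C5 substituent; C5 is kept in the insertion and, since ring A is closed afterwards from two trans arms, the ring fusion is trans; C3 and C4 by osmylation anti to the axial methyl on C10.

Key step: step 4

Remark on the chemistry: the (2R,5R)-auxiliary is assumed to lead to the (4S)-cyclobutenone 7 by the model given in step 2; should the other face be preferred, the (2S,5S)-amine is used and nothing else changes.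

**Route**

Step 1
Reactants: 1 3-methylbut-3-enoic acid; 2 (2R,5R)-2,5-dimethylpyrrolidine
Product: 3 1-[(2R,5R)-2,5-dimethylpyrrolidin-1-yl]-3-methylbut-3-en-1-one
Conditions: DCC, HOBt (cat.), CH2Cl2, 0 to 20 °C
Reagents that add atoms: none
Why: Carbodiimide-mediated amide coupling; the β,γ-unsaturated acid is used so that α-deprotonation in step 2 gives the vinyl-substituted keteniminium ion directly, and no stereocentre is formed.

Step 2
Reactants: 3 1-[(2R,5R)-2,5-dimethylpyrrolidin-1-yl]-3-methylbut-3-en-1-one; 4 propyne
Product: 7 (4S)-3-methyl-4-(prop-1-en-2-yl)cyclobut-2-en-1-one, via keteniminium triflate 5 (not isolated), via cyclobuteniminium triflate 6 (not isolated)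
Conditions: Tf2O, 2,4,6-collidine, CH2Cl2, −30 °C; propyne (excess), −30 to 20 °C; then H2O, 20 °C
Reagents that add atoms: water, O
Why: Keteniminium–alkyne [2+2] cycloaddition: O-triflation and α-deprotonation of 3 should give the vinyl-substituted keteniminium ion 5, whose iminium carbon bonds to the terminal carbon of propyne and whose α-carbon to the methyl-bearing carbon, and hydrolysis of 6 frees the ketone; the alkyne should approach from the hydrogen side of the α-carbon and close onto it on the side of the pyrrolidine not blocked by a ring methyl, which sets the one new stereocentre (C4 of 7, later C5), a centre that cannot epimerise by enolisation because the enol would be a cyclobutadiene.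

Step 3
Reactants: 7 (4S)-3-methyl-4-(prop-1-en-2-yl)cyclobut-2-en-1-one; 8 but-3-en-1-ylmagnesium bromide
Product: 10 (2S,3R)-3-(but-3-en-1-yl)-3-methyl-2-(prop-1-en-2-yl)cyclobutan-1-one, via magnesium enolate 9 (not isolated)
Conditions: CuBr·SMe2 (20 mol%), THF, −78 °C; then sat. aq. NH4Cl, −78 °C
Reagents that add atoms: none
Why: Copper-catalysed conjugate addition of the Grignard reagent to the strained enone builds the quaternary C10; the butenyl group should enter the flat four-membered ring on the face opposite the isopropenyl group on the neighbouring carbon, which places methyl cis to isopropenyl, and protonation of enolate 9 at its CH carbon creates no further centre.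

Step 4
Reactants: 10 (2S,3R)-3-(but-3-en-1-yl)-3-methyl-2-(prop-1-en-2-yl)cyclobutan-1-one; 11 trimethyl[(2-methylbut-3-yn-2-yl)oxy]silane
Product: 15 (4S,5R)-5-(but-3-en-1-yl)-2-(2-hydroxypropan-2-yl)-5-methyl-4-(prop-1-en-2-yl)cyclohex-2-en-1-one, via acyl(allyl)nickelacycle 12 (not isolated), via acyl(alkenyl)nickelacycle 13 (not isolated), via silyl ether 14 (not isolated)
Conditions: Ni(cod)2 (10 mol%), 1,3-bis(2,6-diisopropylphenyl)imidazol-2-ylidene (IPr, 10 mol%), toluene, 60 °C, slow addition of 11; then citric acid, MeOH, 20 °C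
Reagents that add atoms: none
Why: Proposed new method: zerovalent nickel, bound to the isopropenyl alkene of 10, should insert into the strained allylic C8–C5 bond to give the acyl(allyl)nickelacycle 12, the alkyne should then insert into the Ni–C5 bond with C5 going to its unsubstituted terminus (13), and acyl–alkenyl reductive elimination should release 14 and the catalyst, the driving force being the loss of the cyclobutanone strain. The closest known reaction type is the nickel-catalysed insertion of internal alkynes into 3-substituted cyclobutanones (formal [4+2]), which has not been shown on a 2-alkenyl-3,3-disubstituted cyclobutanone, on the more substituted acyl–carbon bond or with a terminal propargylic ether. Ring B, the only ring closed, is formed as a six-membered ring by C(sp2)–C(sp2) reductive elimination from the seven-membered nickelacycle, that is, by a net two-carbon ring expansion of the four-membered ring. No new stereocentre arises: C5 is carried over with retention, since nickel takes the place of C8 on the same face and C5 has no β-hydrogen (C4 is sp2 and C10 is quaternary), and C10 is not touched. The step needs cleavage of C8–C5 and not of C8–C9, which the allylic position of C5 and the alkene as an internal ligand should secure, and it needs the head-to-tail orientation of the alkyne, which the bulk of the tertiary propargylic carbon and of the carbene ligand should secure by keeping that carbon on nickel and away from C5. Mild acidic methanolysis then removes the silyl ether.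

Step 5
Reactants: 15 (4S,5R)-5-(but-3-en-1-yl)-2-(2-hydroxypropan-2-yl)-5-methyl-4-(prop-1-en-2-yl)cyclohex-2-en-1-one
Product: 16 (4aR,8aR)-3-(2-hydroxypropan-2-yl)-5,8a-dimethyl-4a,7,8,8a-tetrahydronaphthalen-2(1H)-one
Conditions: second-generation Grubbs catalyst RuCl2(=CHPh)(PCy3)(H2IMes) (5 mol%), CH2Cl2 (0.005 M), 40 °C
Reagents that add atoms: none
Why: Ring-closing metathesis between the terminal butenyl alkene and the isopropenyl group closes ring A as the trisubstituted C3=C4 alkene; the two arms are trans on ring B, so the ring fusion is trans by construction, and the electron-poor enone alkene should not take part.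

Step 6
Reactants: 16 (4aR,8aR)-3-(2-hydroxypropan-2-yl)-5,8a-dimethyl-4a,7,8,8a-tetrahydronaphthalen-2(1H)-one
Product: 17 (4aR,5S,6R,8aR)-5,6-dihydroxy-3-(2-hydroxypropan-2-yl)-5,8a-dimethyl-4a,5,6,7,8,8a-hexahydronaphthalen-2(1H)-one
Conditions: OsO4 (2 mol%), NMO, acetone/H2O, 0 to 20 °C
Reagents that add atoms: osmium tetroxide, O=[Os](=O)(=O)=O; N-methylmorpholine N-oxide, C[N+]1([O-])CCOCC1; water, O
Why: Osmium-catalysed syn-dihydroxylation should take the electron-rich trisubstituted C3=C4 alkene and not the enone, from the face opposite the axial C10 methyl of the trans-fused bicycle, which gives the cis-diol with both oxygens anti to that methyl (C3 R, C4 S).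

Step 7
Reactants: 17 (4aR,5S,6R,8aR)-5,6-dihydroxy-3-(2-hydroxypropan-2-yl)-5,8a-dimethyl-4a,5,6,7,8,8a-hexahydronaphthalen-2(1H)-one; 18 3-methylbut-2-enoyl chloride
Product: 19 (1S,2R,4aR,8aR)-1-hydroxy-7-(2-hydroxypropan-2-yl)-1,4a-dimethyl-6-oxo-1,2,3,4,4a,5,6,8a-octahydronaphthalen-2-yl 3-methylbut-2-enoate
Conditions: pyridine, DMAP (cat.), CH2Cl2, 0 °C
Reagents that add atoms: none
Why: Acylation of the only secondary hydroxyl group; the tertiary hydroxyls at C4 and C11 should not react under these mild conditions and no stereocentre is touched.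

**Compound list**

1 | 3-methylbut-3-enoic acid | C=C(C)CC(=O)O | starting material
2 | (2R,5R)-2,5-dimethylpyrrolidine | C[C@@H]1CC[C@@H](C)N1 | starting material
3 | 1-[(2R,5R)-2,5-dimethylpyrrolidin-1-yl]-3-methylbut-3-en-1-one | C=C(C)CC(=O)N1[C@H](C)CC[C@H]1C | intermediate
4 | propyne | CC#C | starting material
5 | (2R,5R)-2,5-dimethyl-1-(3-methylbuta-1,3-dien-1-ylidene)pyrrolidin-1-ium trifluoromethanesulfonate | C=C(C)C=C=[N+]1[C@H](C)CC[C@H]1C.[O-]S(=O)(=O)C(F)(F)F | intermediate
6 | (2R,5R)-2,5-dimethyl-1-[(4S)-3-methyl-4-(prop-1-en-2-yl)cyclobut-2-en-1-ylidene]pyrrolidin-1-ium trifluoromethanesulfonate | CC(=C)[C@H]1C(C)=CC1=[N+]2[C@H](C)CC[C@H]2C.[O-]S(=O)(=O)C(F)(F)F | intermediate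
7 | (4S)-3-methyl-4-(prop-1-en-2-yl)cyclobut-2-en-1-one | O=C1C=C(C)[C@@H]1C(C)=C | intermediate
8 | but-3-en-1-ylmagnesium bromide | C=CCC[Mg]Br | starting material
9 | bromomagnesium (3R,4S)-3-(but-3-en-1-yl)-3-methyl-4-(prop-1-en-2-yl)cyclobut-1-en-1-olate | C=CCC[C@]1(C)C=C(O[Mg]Br)[C@H]1C(C)=C | intermediate
10 | (2S,3R)-3-(but-3-en-1-yl)-3-methyl-2-(prop-1-en-2-yl)cyclobutan-1-one (isopropenyl cis to methyl) | C=CCC[C@]1(C)CC(=O)[C@H]1C(C)=C | intermediate
11 | trimethyl[(2-methylbut-3-yn-2-yl)oxy]silane | C#CC(C)(C)O[Si](C)(C)C | starting material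
12 | acyl(allyl)nickelacycle: nickel inserted between C1 and C2 of 10, a 2-nickelacyclopentanone (carbene ligand on nickel not drawn) | C=CCC[C@]1(C)CC(=O)[Ni][C@H]1C(C)=C | intermediate
13 | acyl(alkenyl)nickelacycle: seven-membered ring after insertion of 11 into the nickel–carbon bond of 12 (carbene ligand on nickel not drawn) | C=CCC[C@]1(C)CC(=O)[Ni]C(C(C)(C)O[Si](C)(C)C)=C[C@H]1C(C)=C | intermediate
14 | (4S,5R)-5-(but-3-en-1-yl)-5-methyl-4-(prop-1-en-2-yl)-2-[2-(trimethylsilyloxy)propan-2-yl]cyclohex-2-en-1-one | C=CCC[C@]1(C)CC(=O)C(C(C)(C)O[Si](C)(C)C)=C[C@H]1C(C)=C | intermediate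
15 | (4S,5R)-5-(but-3-en-1-yl)-2-(2-hydroxypropan-2-yl)-5-methyl-4-(prop-1-en-2-yl)cyclohex-2-en-1-one | C=CCC[C@]1(C)CC(=O)C(C(C)(C)O)=C[C@H]1C(C)=C | intermediate
16 | (4aR,8aR)-3-(2-hydroxypropan-2-yl)-5,8a-dimethyl-4a,7,8,8a-tetrahydronaphthalen-2(1H)-one (trans-fused; (5R,10R)-11-hydroxyeudesma-3,6-dien-8-one) | CC1=CCC[C@]2(C)CC(=O)C(C(C)(C)O)=C[C@@H]12 | intermediate
17 | (4aR,5S,6R,8aR)-5,6-dihydroxy-3-(2-hydroxypropan-2-yl)-5,8a-dimethyl-4a,5,6,7,8,8a-hexahydronaphthalen-2(1H)-one ((3R,4S,5R,10R)-3,4,11-trihydroxyeudesm-6-en-8-one) | O[C@@H]1CC[C@]2(C)CC(=O)C(C(C)(C)O)=C[C@H]2[C@]1(C)O | intermediate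
18 | 3-methylbut-2-enoyl chloride | CC(C)=CC(=O)Cl | starting material
19 | (1S,2R,4aR,8aR)-1-hydroxy-7-(2-hydroxypropan-2-yl)-1,4a-dimethyl-6-oxo-1,2,3,4,4a,5,6,8a-octahydronaphthalen-2-yl 3-methylbut-2-enoate | CC(C)=CC(=O)O[C@@H]1CC[C@]2(C)CC(=O)C(C(C)(C)O)=C[C@H]2[C@]1(C)O | target

**Step count and risks**

Total step count: 7. Longest linear sequence: 7 steps (the route is linear).

Steps most likely to fail:

1. Step 4 (Proposed new method). Processes that may defeat it: opening of the unsubstituted C8–C9 bond, insertion of the alkyne in the reverse sense, insertion of the tethered butenyl alkene or a 1,3-acyl shift in place of the alkyne insertion, loss of configuration at C5 by face exchange of the allylnickel unit, and oligomerisation of the terminal alkyne. Fallback with known chemistry, setting out from 8 and coming back at 15: iron-catalysed cross-coupling of 8 with (E)-4-oxopent-2-en-2-yl 4-methylbenzenesulfonate (Fe(acac)3, THF, −20 °C) should give, with retention of geometry, (E)-4-methylocta-3,7-dien-2-one F1. A Diels–Alder reaction of F1 with 2-(trimethylsilyloxy)buta-1,3-diene under a chiral cationic oxazaborolidine Lewis acid should give 1-[(1R,6R)-6-(but-3-en-1-yl)-6-methyl-4-(trimethylsilyloxy)cyclohex-3-en-1-yl]ethan-1-one F2, the E geometry placing acetyl cis to methyl and the catalyst fixing the absolute sense. Wittig methylenation (Ph3P=CH2) should turn the acetyl group into isopropenyl, giving {[(4S,5R)-5-(but-3-en-1-yl)-5-methyl-4-(prop-1-en-2-yl)cyclohex-1-en-1-yl]oxy}trimethylsilane F3. Saegusa oxidation (Pd(OAc)2, MeCN) should give (4S,5R)-5-(but-3-en-1-yl)-5-methyl-4-(prop-1-en-2-yl)cyclohex-2-en-1-one F4. Conjugate addition of Me2AlSPh with capture of the aluminium enolate by acetone should give (4S,5R)-5-(but-3-en-1-yl)-2-(2-hydroxypropan-2-yl)-5-methyl-3-(phenylsulfanyl)-4-(prop-1-en-2-yl)cyclohexan-1-one F5, and oxidation to the sulfoxide (NaIO4) with syn-elimination on warming should give 15.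

2. Step 2. Processes that may defeat it: low facial selectivity of the auxiliary, a competing [4+2] mode of the vinyl-substituted keteniminium ion, and electrocyclic ring opening of the 4-alkenylcyclobutenone on warming. Fallback, setting out from 18 and coming back at 7: isopropenylketene, made from 18 with Et3N, should add [2+2] to ethynyl (1R,2S,5R)-menthyl ether to give the 3-alkoxy-4-isopropenylcyclobutenone as two diastereomers. Of these, (4R)-3-{[(1R,2S,5R)-5-methyl-2-(propan-2-yl)cyclohexyl]oxy}-4-(prop-1-en-2-yl)cyclobut-2-en-1-one F6 is separated by crystallisation or chromatography. 1,2-Addition of MeLi and acidic work-up (carbonyl transposition of the vinylogous ester with loss of menthol) should give 7.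

3. Step 7. Processes that may defeat it: slow acylation of the hindered axial hydroxyl next to a quaternary carbon, acylation of a tertiary hydroxyl under forcing conditions, and migration of the double bond of the acyl group out of conjugation through a vinylketene. Fallback, setting out from 17 and coming back at 19: Bu2SnO (toluene, reflux, removal of water) should give the 3,4-O-dibutylstannylene acetal of 17 F7, in which the secondary oxygen is the nucleophilic one, and treatment with 18 at 0 °C followed by aqueous work-up should give 19.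

Further compounds
F1 | step 4 | (E)-4-methylocta-3,7-dien-2-one | CC(=O)/C=C(\C)CCC=C
F2 | step 4 | 1-[(1R,6R)-6-(but-3-en-1-yl)-6-methyl-4-(trimethylsilyloxy)cyclohex-3-en-1-yl]ethan-1-one | C=CCC[C@]1(C)CC(O[Si](C)(C)C)=CC[C@H]1C(C)=O
F3 | step 4 | {[(4S,5R)-5-(but-3-en-1-yl)-5-methyl-4-(prop-1-en-2-yl)cyclohex-1-en-1-yl]oxy}trimethylsilane | C=CCC[C@]1(C)CC(O[Si](C)(C)C)=CC[C@H]1C(C)=C
F4 | step 4 | (4S,5R)-5-(but-3-en-1-yl)-5-methyl-4-(prop-1-en-2-yl)cyclohex-2-en-1-one | C=CCC[C@]1(C)CC(=O)C=C[C@H]1C(C)=C
F5 | step 4 | (4S,5R)-5-(but-3-en-1-yl)-2-(2-hydroxypropan-2-yl)-5-methyl-3-(phenylsulfanyl)-4-(prop-1-en-2-yl)cyclohexan-1-one | C=CCC[C@]1(C)CC(=O)C(C(C)(C)O)C(Sc2ccccc2)[C@H]1C(C)=C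
F6 | step 2 | (4R)-3-{[(1R,2S,5R)-5-methyl-2-(propan-2-yl)cyclohexyl]oxy}-4-(prop-1-en-2-yl)cyclobut-2-en-1-one | CC(C)[C@@H]1CC[C@@H](C)C[C@H]1OC2=CC(=O)[C@@H]2C(C)=C
F7 | step 7 | 3,4-O-dibutylstannylene acetal of 17 | CCCC[Sn]3(CCCC)O[C@@H]1CC[C@]2(C)CC(=O)C(C(C)(C)O)=C[C@H]2[C@]1(C)O3
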